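**Plan**
- Ring D (the hydroquinone ring) carries a free phenolic oxygen on the ring carbon directly beside the one that bears the ethylene bridge. This ortho O/CH2 pair is the retron of an o-quinone methide, so the first cut is the CH2–CH2 bond between rings C and D: the ring-D methylene is the electrophilic exocyclic carbon of the quinone methide, the ring-C methylene a benzylic Grignard carbon.
- Second cut: the diaryl ether C–O bond (ring B oxygen to ring C), made by SNAr on 4-fluorobenzaldehyde. Third cut: the ring A/ring B bridge, made as a stilbene C=C by Horner–Wadsworth–Emmons olefination and kept as an alkene until the end.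
- Forward: olefination (A=B), SNAr (B–O–C), CHO → CH2OH → CH2Cl. Separately, 4-(benzyloxy)phenol → ortho-formylation → O-Boc → CH2OH gives the quinone methide precursor. The two fragments are then joined.
- One final hydrogenation saturates the stilbene and removes both benzyl ethers.
- Stereochemistry: the target has no stereocentre; the E-alkene is a temporary helper that the last step removes.

Key step: step 8

Remark: compounds 1, 2, 4 and 8 are taken to be commercial; the geometry of the temporary C=C bond is of no consequence because it is hydrogenated in the last step.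

**Route**

Step 1
Reactants: 1 4-(benzyloxy)-3-hydroxybenzaldehyde; 2 diethyl (3-methoxybenzyl)phosphonate
Product: 3 2-(benzyloxy)-5-[(E)-2-(3-methoxyphenyl)ethenyl]phenol
Conditions: KOtBu (2.5 equiv), THF, 0 °C → rt; aq HCl work-up
Reagents that add atoms: none
Why: Horner–Wadsworth–Emmons olefination of a non-enolisable aryl aldehyde with an aryl-stabilised phosphonate carbanion, in which the first equivalent of base only forms a phenoxide that is meta to the formyl group and so does not deactivate it by resonance, and the E-alkene is expected.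

Step 2
Reactants: 3 2-(benzyloxy)-5-[(E)-2-(3-methoxyphenyl)ethenyl]phenol; 4 4-fluorobenzaldehyde
Product: 5 4-{2-(benzyloxy)-5-[(E)-2-(3-methoxyphenyl)ethenyl]phenoxy}benzaldehyde
Conditions: K2CO3, DMF, 110 °C
Reagents that add atoms: none
Why: Nucleophilic aromatic substitution (addition–elimination) of the phenoxide on a fluoroarene activated by the para formyl group should give the diaryl ether.

Step 3
Reactants: 5 4-{2-(benzyloxy)-5-[(E)-2-(3-methoxyphenyl)ethenyl]phenoxy}benzaldehyde
Product: 6 (4-{2-(benzyloxy)-5-[(E)-2-(3-methoxyphenyl)ethenyl]phenoxy}phenyl)methanol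
Conditions: NaBH4, THF–MeOH, 0 °C
Reagents that add atoms: none
Why: Borohydride reduction of an aryl aldehyde to the primary benzylic alcohol leaves the stilbene and the ethers untouched.

Step 4
Reactants: 6 (4-{2-(benzyloxy)-5-[(E)-2-(3-methoxyphenyl)ethenyl]phenoxy}phenyl)methanol
Product: 7 1-(benzyloxy)-2-[4-(chloromethyl)phenoxy]-4-[(E)-2-(3-methoxyphenyl)ethenyl]benzene
Conditions: SOCl2 (1.2 equiv), DMF (cat.), CH2Cl2, 0 °C → rt
Reagents that add atoms: thionyl chloride ClS(Cl)=O
Why: Deoxychlorination of a primary benzylic alcohol via its chlorosulfite should proceed readily at this electron-rich benzylic position without affecting the aryl ethers.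

Step 5
Reactants: 8 4-(benzyloxy)phenol
Product: 9 5-(benzyloxy)-2-hydroxybenzaldehyde
Conditions: MgCl2, Et3N, (CH2O)n, MeCN, reflux; aq HCl work-up
Reagents that add atoms: paraformaldehyde (as formaldehyde) C=O
Why: Magnesium-mediated ortho-formylation (Casnati–Skattebøl) delivers formaldehyde within the magnesium phenoxide chelate to the position ortho to the hydroxyl group, the two ortho positions being equivalent and the para position blocked.

Step 6
Reactants: 9 5-(benzyloxy)-2-hydroxybenzaldehyde
Product: 10 4-(benzyloxy)-2-formylphenyl tert-butyl carbonate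
Conditions: Boc2O, i-Pr2NEt, DMAP (cat.), CH2Cl2, 0 °C → rt
Reagents that add atoms: di-tert-butyl dicarbonate CC(C)(C)OC(=O)OC(=O)OC(C)(C)C
Why: DMAP-catalysed O-acylation of the phenol gives the aryl tert-butyl carbonate that later serves as activating group and trigger.

Step 7
Reactants: 10 4-(benzyloxy)-2-formylphenyl tert-butyl carbonate
Product: 11 4-(benzyloxy)-2-(hydroxymethyl)phenyl tert-butyl carbonate
Conditions: BH3·THF, THF, 0 °C; pH 7 buffer
Reagents that add atoms: none
Why: Reduction of the aldehyde with electrophilic borane passes through a neutral alkoxyborane and not a free alkoxide, so the neighbouring carbonate should not migrate and the benzylic alcohol should be isolable.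

Step 8
Reactants: 7 1-(benzyloxy)-2-[4-(chloromethyl)phenoxy]-4-[(E)-2-(3-methoxyphenyl)ethenyl]benzene; 11 4-(benzyloxy)-2-(hydroxymethyl)phenyl tert-butyl carbonate
Product: 15 4-(benzyloxy)-2-[2-(4-{2-(benzyloxy)-5-[(E)-2-(3-methoxyphenyl)ethenyl]phenoxy}phenyl)ethyl]phenol, via benzylic Grignard reagent 12 (not isolated), via migrated benzylic carbonate 13 (not isolated), via o-quinone methide 14 (not isolated)
Conditions: (a) 7, Mg turnings (I2-activated), THF, 0 °C, slow addition; (b) 11 (1.3 equiv), t-BuMgCl (1.3 equiv), Et2O, −78 °C; then the solution of 12, −78 °C → rt; aq NH4Cl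
Reagents that add atoms: none
Why: Deprotonation of 11 by the sacrificial base at −78 °C gives a chloromagnesium alkoxide that attacks the neighbouring aryl carbonate, so that the Boc group moves from the ring-D phenolic oxygen to the benzylic oxygen (13), and the phenoxide so released expels tert-butyl carbonate in a 1,4-elimination to give o-quinone methide 14, to whose exocyclic methylene carbon the benzylic Grignard reagent 12 adds with re-aromatisation to the magnesium phenoxide of 15. The closest known reaction type is the generation of o-quinone methides from o-(tert-butoxycarbonyloxy)benzyl alcohols with organomagnesium reagents, followed by 1,4-addition of a second carbanion. No ring is closed and no stereocentre is formed. The step needs 1,4- over 1,2-addition, which the gain of aromaticity on attack at the exocyclic carbon secures, and it needs the quinone methide to meet the Grignard reagent and not itself, which is secured because 14 is released slowly on warming in the presence of 12. The tert-butylmagnesium chloride is consumed in the fast acid–base step before any 14 exists and so cannot compete as a nucleophile, and the electron-rich stilbene of 12 should not compete with a carbanion as a partner of 14 at low temperature. The event joins the two fragments at the sp3–sp3 level and at the same time frees the ortho phenol of ring D without a separate deprotection.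

Step 9
Reactants: 15 4-(benzyloxy)-2-[2-(4-{2-(benzyloxy)-5-[(E)-2-(3-methoxyphenyl)ethenyl]phenoxy}phenyl)ethyl]phenol
Product: 16 2-[2-(4-{2-hydroxy-5-[2-(3-methoxyphenyl)ethyl]phenoxy}phenyl)ethyl]benzene-1,4-diol
Conditions: H2 (1 atm), 10% Pd/C, EtOAc–MeOH, rt; filtration under argon
Reagents that add atoms: none
Why: Heterogeneous catalytic hydrogenation should saturate the stilbene C=C and cleave both aryl benzyl ethers by hydrogenolysis in one operation, while the aryl methyl ether and the diaryl ether are inert.

**Compound list**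
1 | 4-(benzyloxy)-3-hydroxybenzaldehyde | O=Cc1ccc(OCc2ccccc2)c(O)c1 | starting material
2 | diethyl (3-methoxybenzyl)phosphonate | CCOP(=O)(Cc1cccc(OC)c1)OCC | starting material
3 | 2-(benzyloxy)-5-[(E)-2-(3-methoxyphenyl)ethenyl]phenol | COc1cccc(/C=C/c2ccc(OCc3ccccc3)c(O)c2)c1 | intermediate
4 | 4-fluorobenzaldehyde | O=Cc1ccc(F)cc1 | starting material
5 | 4-{2-(benzyloxy)-5-[(E)-2-(3-methoxyphenyl)ethenyl]phenoxy}benzaldehyde | COc1cccc(/C=C/c2ccc(OCc3ccccc3)c(Oc3ccc(C=O)cc3)c2)c1 | intermediate
6 | (4-{2-(benzyloxy)-5-[(E)-2-(3-methoxyphenyl)ethenyl]phenoxy}phenyl)methanol | COc1cccc(/C=C/c2ccc(OCc3ccccc3)c(Oc3ccc(CO)cc3)c2)c1 | intermediate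
7 | 1-(benzyloxy)-2-[4-(chloromethyl)phenoxy]-4-[(E)-2-(3-methoxyphenyl)ethenyl]benzene | COc1cccc(/C=C/c2ccc(OCc3ccccc3)c(Oc3ccc(CCl)cc3)c2)c1 | intermediate
8 | 4-(benzyloxy)phenol | Oc1ccc(OCc2ccccc2)cc1 | starting material
9 | 5-(benzyloxy)-2-hydroxybenzaldehyde | O=Cc1cc(OCc2ccccc2)ccc1O | intermediate
10 | 4-(benzyloxy)-2-formylphenyl tert-butyl carbonate | CC(C)(C)OC(=O)Oc1ccc(OCc2ccccc2)cc1C=O | intermediate
11 | 4-(benzyloxy)-2-(hydroxymethyl)phenyl tert-butyl carbonate | CC(C)(C)OC(=O)Oc1ccc(OCc2ccccc2)cc1CO | intermediate
12 | (4-{2-(benzyloxy)-5-[(E)-2-(3-methoxyphenyl)ethenyl]phenoxy}benzyl)magnesium chloride | COc1cccc(/C=C/c2ccc(OCc3ccccc3)c(Oc3ccc(C[Mg]Cl)cc3)c2)c1 | intermediate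
13 | chloromagnesium 4-(benzyloxy)-2-{[(tert-butoxycarbonyl)oxy]methyl}phenoxide | CC(C)(C)OC(=O)OCc1cc(OCc2ccccc2)ccc1O[Mg]Cl | intermediate
14 | 4-(benzyloxy)-6-methylidenecyclohexa-2,4-dien-1-one | C=C1C=C(OCc2ccccc2)C=CC1=O | intermediate
15 | 4-(benzyloxy)-2-[2-(4-{2-(benzyloxy)-5-[(E)-2-(3-methoxyphenyl)ethenyl]phenoxy}phenyl)ethyl]phenol | COc1cccc(/C=C/c2ccc(OCc3ccccc3)c(Oc3ccc(CCc4cc(OCc5ccccc5)ccc4O)cc3)c2)c1 | intermediate
16 | 2-[2-(4-{2-hydroxy-5-[2-(3-methoxyphenyl)ethyl]phenoxy}phenyl)ethyl]benzene-1,4-diol | COc1cccc(CCc2ccc(O)c(Oc3ccc(CCc4cc(O)ccc4O)cc3)c2)c1 | target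

**Step count:** 9 steps in total; longest linear sequence 6 steps (1, 2, 3, 4, 8, 9).

**Steps most likely to fail**

Step 8. What may go wrong: Wurtz-type homocoupling of the electron-rich benzylic chloride during magnesium insertion, which lowers the titre of the Grignard reagent and leaves the quinone methide to oligomerise. Fallback, setting out from 7 and 9 and coming back at 16: 7 is heated with triphenylphosphine in toluene to give the benzylic triphenylphosphonium chloride F1. 9 is O-benzylated (BnBr, K2CO3, DMF) to 2,5-bis(benzyloxy)benzaldehyde F2. Wittig reaction of the ylide from F1 (KOtBu, THF) with F2 should give the bis-stilbene tris(benzyl ether) F3 as an E/Z mixture at the new alkene. Hydrogenation (H2, Pd/C) then saturates both alkenes and removes all three benzyl groups to give 16 directly.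

Step 1. What may go wrong: incomplete olefination, because under the dianionic conditions the potassium phenoxide of 1 may precipitate and add the phosphonate carbanion only slowly. Fallback, setting out from 1 and coming back at 6: the phenol is capped first by SNAr with methyl 4-fluorobenzoate (K2CO3, DMSO, 130 °C) to give methyl 4-[2-(benzyloxy)-5-formylphenoxy]benzoate F4. Olefination of F4 with 2 (NaH, THF) should give the stilbene ester methyl 4-{2-(benzyloxy)-5-[(E)-2-(3-methoxyphenyl)ethenyl]phenoxy}benzoate F5. Reduction of the ester with DIBAL-H (CH2Cl2, −78 → 0 °C) gives 6.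

Step 7. What may go wrong: migration of the carbonate to the newly formed benzylic oxygen during reduction or work-up, with premature quinone methide formation and over-reduction to the methylphenol. Fallback, setting out from 9 and coming back at 11: the order is reversed. 9 is reduced with NaBH4 (MeOH, 0 °C) to 4-(benzyloxy)-2-(hydroxymethyl)phenol F6. Its phenol, the only site ionised by a weak base, is then converted selectively into the carbonate (Boc2O, K2CO3, 18-crown-6, THF, 0 °C) to give 11.

**Further compounds**
F1 | step 8 | (4-{2-(benzyloxy)-5-[(E)-2-(3-methoxyphenyl)ethenyl]phenoxy}benzyl)triphenylphosphonium chloride | COc1cccc(/C=C/c2ccc(OCc3ccccc3)c(Oc3ccc(C[P+](c4ccccc4)(c4ccccc4)c4ccccc4)cc3)c2)c1.[Cl-]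
F2 | step 8 | 2,5-bis(benzyloxy)benzaldehyde | O=Cc1cc(OCc2ccccc2)ccc1OCc1ccccc1
F3 | step 8 | 1-(benzyloxy)-2-(4-{2-[2,5-bis(benzyloxy)phenyl]ethenyl}phenoxy)-4-[(E)-2-(3-methoxyphenyl)ethenyl]benzene (new alkene E/Z, not specified) | COc1cccc(/C=C/c2ccc(OCc3ccccc3)c(Oc3ccc(C=Cc4cc(OCc5ccccc5)ccc4OCc4ccccc4)cc3)c2)c1
F4 | step 1 | methyl 4-[2-(benzyloxy)-5-formylphenoxy]benzoate | COC(=O)c1ccc(Oc2cc(C=O)ccc2OCc2ccccc2)cc1
F5 | step 1 | methyl 4-{2-(benzyloxy)-5-[(E)-2-(3-methoxyphenyl)ethenyl]phenoxy}benzoate | COc1cccc(/C=C/c2ccc(OCc3ccccc3)c(Oc3ccc(C(=O)OC)cc3)c2)c1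
F6 | step 7 | 4-(benzyloxy)-2-(hydroxymethyl)phenol | OCc1cc(OCc2ccccc2)ccc1O
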